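The route rests on disconnecting the O1'–C2' bond of ring F in the lower (catechin) unit. C2' is benzylic to catechol ring E, carries the ring-D oxygen O1' and lies trans to O3'. A C2' cation bridged by a C3' ester and faced by the C8a' phenol should therefore close ring F 2',3'-trans. Anodic decarboxylation of a C2' carboxylic acid supplies that cation in one operation, so the acid stereocentre is irrelevant. The precursor is the benzylated EGCG C4β–C8' adduct of a ring-D phenol carrying at C4a' the chain CH2–CH(OLev)–CH(ArE)–CO2H. Levulinate is chosen as the C3' ester because hydrazine later removes it without touching the gallate. Both halves are built separately and joined by Lewis-acid coupling.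

Key step: step 16

Remark (assumption): (−)-epigallocatechin, 3,4,5-tris(benzyloxy)benzoic acid, 3,5-bis(benzyloxy)phenol, 3,4-bis(benzyloxy)phenylacetic acid, (R)-4-benzyl-2-oxazolidinone and levulinic anhydride are taken as purchasable. Flavan numbering is used, with primes for the lower unit; rings A–C belong to the upper unit and D–F to the lower unit. In the open-chain fragment, C2, C3 and C4 of the butanoate are C2', C3' and C4'. Lev = 4-oxopentanoyl, ArE = 3,4-bis(benzyloxy)phenyl.

Step 1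
Reactants: 1 (−)-epigallocatechin
Product: 2 5,7,3',4',5'-penta-O-benzyl-(−)-epigallocatechin (2R,3R; free 3-OH)
Conditions: BnBr (5.5 equiv), K2CO3, DMF, 0 °C to rt, Ar
Reagents that add atoms: benzyl bromide, BrCc1ccccc1
Why: Williamson etherification of the five phenols by SN2 on benzyl bromide; carbonate does not ionise the secondary 3-OH, which stays free, and the inert atmosphere protects the pyrogallol ring, so the C2/C3 centres are untouched.

Step 2
Reactants: 2 penta-O-benzyl-(−)-epigallocatechin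
Product: 3 (2R,3R,4S)-4-(2-ethoxyethoxy)-penta-O-benzyl-epigallocatechin (4β-alkoxy, free 3-OH)
Conditions: DDQ, 2-ethoxyethanol, CH2Cl2, rt
Reagents that add atoms: 2-ethoxyethanol, CCOCCO
Why: DDQ benzylic oxidation (hydride abstraction) at C4, which is activated by the ring-A oxygens, with capture of the cation by the alcohol anti to the C2 aryl and C3 hydroxyl groups; this sets C4 as 4β (3,4-trans), as is known for benzylated flavan-3-ols with a free 3-OH.

Step 3
Reactants: 3 4β-(2-ethoxyethoxy)-penta-O-benzyl-epigallocatechin; 4 3,4,5-tris(benzyloxy)benzoic acid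
Product: 6 (2R,3R,4S)-4-(2-ethoxyethoxy)-octa-O-benzyl-epigallocatechin gallate (4β-alkoxy), via O-acylisourea 5 (not isolated)
Conditions: DCC, DMAP, CH2Cl2, 0 °C to rt
Reagents that add atoms: none
Why: Steglich esterification; DCC activates the acid and DMAP transfers the acyl group to the 3-OH under non-acidic conditions that spare the acid-labile C4 ether, and no bond to C3 is broken, so its configuration is kept.

Step 4
Reactants: 7 3,5-bis(benzyloxy)phenol; 8 allyl bromide
Product: 9 1-(allyloxy)-3,5-bis(benzyloxy)benzene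
Conditions: K2CO3, acetone, reflux
Reagents that add atoms: none
Why: Williamson O-allylation of the phenoxide.

Step 5
Reactants: 9 1-(allyloxy)-3,5-bis(benzyloxy)benzene
Product: 10 2-allyl-3,5-bis(benzyloxy)phenol
Conditions: PhNEt2, 190 °C, Ar
Reagents that add atoms: none
Why: aromatic Claisen rearrangement; the [3,3] shift can deliver the allyl group only to an ortho carbon (the two are equivalent), and tautomerisation restores the phenol.

Step 6
Reactants: 10 2-allyl-3,5-bis(benzyloxy)phenol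
Product: 11 [2-allyl-3,5-bis(benzyloxy)phenoxy]triisopropylsilane
Conditions: iPr3SiCl, imidazole, DMF, rt
Reagents that add atoms: chlorotriisopropylsilane, CC(C)[Si](Cl)(C(C)C)C(C)C
Why: silylation of the phenol; the silyl ether prevents lactol formation with the aldehyde made in step 7 and should survive the basic steps 10 and 11.

Step 7
Reactants: 11 [2-allyl-3,5-bis(benzyloxy)phenoxy]triisopropylsilane
Product: 13 2-[2,4-bis(benzyloxy)-6-(triisopropylsilyloxy)phenyl]acetaldehyde, via vicinal diol 12 (not isolated)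
Conditions: OsO4 (cat.), NaIO4, 2,6-lutidine, dioxane/H2O, rt
Reagents that add atoms: sodium periodate, [Na+].[O-]I(=O)(=O)=O (aldehyde oxygen, relayed through catalytic OsO4, O=[Os](=O)(=O)=O)
Why: Lemieux–Johnson oxidation (catalytic dihydroxylation of the terminal alkene, then periodate cleavage of the diol), chosen over ozonolysis because ozone attacks electron-rich benzyloxyarenes.

Step 8
Reactants: 14 3,4-bis(benzyloxy)phenylacetic acid; 15 (R)-4-benzyl-2-oxazolidinone
Product: 17 (R)-4-benzyl-3-{[3,4-bis(benzyloxy)phenyl]acetyl}oxazolidin-2-one, via mixed pivalic anhydride 16 (not isolated)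
Conditions: PivCl, Et3N, THF, −20 °C; then 15, LiCl, rt
Reagents that add atoms: none
Why: N-acylation of the oxazolidinone through the mixed pivalic anhydride, with LiCl/Et3N activating the carbamate N–H.

Step 9
Reactants: 17 (R)-4-benzyl-3-{[3,4-bis(benzyloxy)phenyl]acetyl}oxazolidin-2-one; 13 2-[2,4-bis(benzyloxy)-6-(triisopropylsilyloxy)phenyl]acetaldehyde
Product: 19 (R)-4-benzyl-3-[(2R,3S)-2-[3,4-bis(benzyloxy)phenyl]-4-[2,4-bis(benzyloxy)-6-(triisopropylsilyloxy)phenyl]-3-hydroxybutanoyl]oxazolidin-2-one, via Z dibutylboron enolate 18 (not isolated)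
Conditions: Bu2BOTf, iPr2NEt, CH2Cl2, −78 to 0 °C; then 13, −78 to 0 °C; pH 7 buffer, MeOH, H2O2, 0 °C
Reagents that add atoms: none
Why: Evans syn aldol; the Z boron enolate adds through a Zimmerman–Traxler chair on the face away from the auxiliary benzyl group, which sets C3' as S (and C2' as R, a centre that step 16 erases).

Step 10
Reactants: 19 Evans syn aldol imide
Product: 21 (2R,3S)-2-[3,4-bis(benzyloxy)phenyl]-4-[2,4-bis(benzyloxy)-6-(triisopropylsilyloxy)phenyl]-3-hydroxybutanoic acid, via peroxy acid 20 (not isolated)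
Conditions: LiOH, H2O2, THF/H2O, 0 °C; Na2SO3; 1 M HCl to pH 3
Reagents that add atoms: hydrogen peroxide, OO (as LiOOH; supplies the carboxyl OH oxygen)
Why: hydroperoxide-mediated hydrolysis of the imide, selective for the exocyclic carbonyl; it is done before O3' is acylated so that no β-acyloxy carbonyl compound meets strong base.

Step 11
Reactants: 21 (2R,3S)-hydroxy acid; 8 allyl bromide
Product: 22 allyl (2R,3S)-2-[3,4-bis(benzyloxy)phenyl]-4-[2,4-bis(benzyloxy)-6-(triisopropylsilyloxy)phenyl]-3-hydroxybutanoate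
Conditions: KHCO3, DMF, rt
Reagents that add atoms: none
Why: SN2 O-alkylation of the potassium carboxylate; the allyl ester can later be removed under neutral conditions.

Step 12
Reactants: 22 allyl (2R,3S)-hydroxy ester
Product: 23 allyl (2R,3S)-2-[3,4-bis(benzyloxy)phenyl]-4-[2,4-bis(benzyloxy)-6-(triisopropylsilyloxy)phenyl]-3-(4-oxopentanoyloxy)butanoate
Conditions: (Lev)2O, pyridine, DMAP (cat.), CH2Cl2, 0 °C to rt
Reagents that add atoms: levulinic anhydride, CC(=O)CCC(=O)OC(=O)CCC(C)=O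
Why: DMAP-catalysed acylation of the secondary alcohol; the levulinate is the participating group of step 16 and can later be removed by hydrazine, a reagent that does not attack the gallate.

Step 13
Reactants: 23 allyl (2R,3S)-levulinate silyl ether
Product: 24 allyl (2R,3S)-2-[3,4-bis(benzyloxy)phenyl]-4-[2,4-bis(benzyloxy)-6-hydroxyphenyl]-3-(4-oxopentanoyloxy)butanoate
Conditions: Bu4NF, AcOH, THF, 0 °C
Reagents that add atoms: none
Why: fluoride cleavage of the aryl silyl ether, buffered with acetic acid so that the phenoxide is protonated at once and β-elimination of the levulinate is avoided.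

Step 14
Reactants: 6 4β-(2-ethoxyethoxy) electrophile; 24 ring-D phenol (2.5 equiv, excess recovered)
Product: 25 allyl ester of the seco-acid: octa-O-benzyl-EGCG bonded from C4 (4β) to C8' of a 2-hydroxy-4,6-bis(benzyloxy)phenyl ring D that carries at C4a' the chain CH2–CH(OLev)–CH(ArE)–CO2allyl (3'S, 2'R)
Conditions: Me3SiOTf (0.3 equiv), 4 Å MS, CH2Cl2, −78 to −40 °C; NaHCO3
Reagents that add atoms: none
Why: Lewis-acid-mediated Friedel–Crafts coupling after ionisation at C4; ring D should react at C8', ortho to the free hydroxyl and less hindered than C6' between two benzyloxy groups, and from the β face anti to the C2 aryl and C3 galloyloxy groups, giving the 4β (3,4-trans) C4–C8' bond.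

Step 15
Reactants: 25 allyl ester of the seco-acid
Product: 26 seco-acid: as 25 with the chain CH2–CH(OLev)–CH(ArE)–CO2H (3'S, 2'R) and the free C8a' phenol
Conditions: Pd(PPh3)4 (5 mol%), morpholine, THF, rt; aq. citric acid wash
Reagents that add atoms: none
Why: Tsuji–Trost deallylation; the zerovalent palladium complex ionises the allyl ester and morpholine traps the allyl fragment, under conditions too mild for β-elimination or ester exchange.

Step 16
Reactants: 26 seco-acid
Product: 29 dodeca-O-benzyl-3'-O-levulinoyl-epigallocatechin-3-O-gallate-(4β→8)-catechin, via C2' benzylic cation 27 (not isolated), via dioxolanylium ion 28 (not isolated)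
Conditions: undivided cell, graphite anode, Pt cathode, constant current (ca. 2 mA/cm2) to 2.2 F/mol, 2,4,6-collidine (3 equiv), nBu4NPF6 (0.1 M), 3 Å MS, CH2Cl2, rt, Ar
Reagents that add atoms: none
Why: Proposed new method: the collidine-paired carboxylate of 26 should undergo net two-electron anodic oxidation with loss of CO2 (oxidation of ring E, the only arene carrying an α-carboxylate, funnels into the same decarboxylation) to give C2' benzylic cation 27, which the C3' levulinate carbonyl captures as the trans-4,5-disubstituted 1,3-dioxolan-2-ylium ion 28. The closest known reaction type is the Hofer–Moest (non-Kolbe) anodic decarboxylation of arylacetic acids with oxygen capture of the benzylic cation, combined here with the acyloxonium-mediated chroman closure known from flavan-3-ol synthesis. Ring F closes when the C8a' phenol oxygen opens 28 at C2' with inversion in a 6-exo-tet mode, forming only the O1'–C2' bond; attack at benzylic C2' instead of C3' follows from the cationic character of that carbon. The new C2' centre is controlled by the existing C3' centre through the bridging ester: the phenol must enter anti to it, so ring E ends trans to O3' (2'R), and both acid epimers converge because the planar cation has lost the old C2' configuration. The step needs chemoselective oxidation at the carboxylate in a molecule with a free phenol and five alkoxyarenes; this rests on the irreversible, decarboxylation-coupled oxidation at the ring-E arylacetate, expected at lower potential than the phenol or the other arenes and able to drain holes formed on them, on a weak base that leaves the phenol un-ionised, and on a charge limit near 2 F/mol that protects the product. Proton loss from 27 to an enol ester is the main competing path and should be outrun by intramolecular capture.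

Step 17
Reactants: 29 dodeca-O-benzyl-3'-O-levulinoyl dimer
Product: 30 dodeca-O-benzyl-epigallocatechin-3-O-gallate-(4β→8)-catechin (free 3'-OH)
Conditions: H2NNH2·AcOH, CH2Cl2/MeOH, rt
Reagents that add atoms: none
Why: hydrazine condenses with the ketone of the levulinate and the hydrazone cyclises to a dihydropyridazinone, releasing the 3'-OH; the gallate, an aryl ester without such a handle, is not attacked.

Step 18
Reactants: 30 dodeca-O-benzyl dimer
Product: 31 epigallocatechin-3-O-gallate-(4β→8)-catechin (target, CNP0129434.1)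
Conditions: H2 (1 atm), Pd(OH)2/C, THF/MeOH/H2O, rt
Reagents that add atoms: none
Why: hydrogenolysis of the twelve benzyl ethers under neutral conditions, which are known to spare gallate esters and the interflavan bond of proanthocyanidins.

Compound list

1 | (−)-epigallocatechin (2R,3R) | O[C@@H]1Cc2c(O)cc(O)cc2O[C@@H]1c1cc(O)c(O)c(O)c1 | starting material
2 | 5,7,3',4',5'-penta-O-benzyl-(−)-epigallocatechin (2R,3R) | O[C@@H]1Cc2c(OCc9ccccc9)cc(OCc9ccccc9)cc2O[C@@H]1c1cc(OCc9ccccc9)c(OCc9ccccc9)c(OCc9ccccc9)c1 | intermediate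
3 | (2R,3R,4S)-4-(2-ethoxyethoxy)-penta-O-benzyl-epigallocatechin (4β-alkoxy, trans to the 3-OH) | O[C@@H]1[C@@H](OCCOCC)c2c(OCc9ccccc9)cc(OCc9ccccc9)cc2O[C@@H]1c1cc(OCc9ccccc9)c(OCc9ccccc9)c(OCc9ccccc9)c1 | intermediate
4 | 3,4,5-tris(benzyloxy)benzoic acid | OC(=O)c1cc(OCc9ccccc9)c(OCc9ccccc9)c(OCc9ccccc9)c1 | starting material
5 | O-acylisourea from 4 and DCC | O=C(OC(=NC1CCCCC1)NC1CCCCC1)c1cc(OCc9ccccc9)c(OCc9ccccc9)c(OCc9ccccc9)c1 | intermediate (not isolated)
6 | (2R,3R,4S)-4-(2-ethoxyethoxy)-octa-O-benzyl-epigallocatechin gallate (4β-alkoxy, trans to the 3-O-galloyl group) | O=C(c6cc(OCc9ccccc9)c(OCc9ccccc9)c(OCc9ccccc9)c6)O[C@@H]1[C@@H](OCCOCC)c7c(OCc9ccccc9)cc(OCc9ccccc9)cc7O[C@@H]1c5cc(OCc9ccccc9)c(OCc9ccccc9)c(OCc9ccccc9)c5 | intermediate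
7 | 3,5-bis(benzyloxy)phenol | Oc1cc(OCc9ccccc9)cc(OCc9ccccc9)c1 | starting material
8 | allyl bromide | C=CCBr | starting material
9 | 1-(allyloxy)-3,5-bis(benzyloxy)benzene | C=CCOc1cc(OCc9ccccc9)cc(OCc9ccccc9)c1 | intermediate
10 | 2-allyl-3,5-bis(benzyloxy)phenol | C=CCc1c(O)cc(OCc9ccccc9)cc1OCc9ccccc9 | intermediate
11 | [2-allyl-3,5-bis(benzyloxy)phenoxy]triisopropylsilane | C=CCc1c(O[Si](C(C)C)(C(C)C)C(C)C)cc(OCc9ccccc9)cc1OCc9ccccc9 | intermediate
12 | 3-[2,4-bis(benzyloxy)-6-(triisopropylsilyloxy)phenyl]propane-1,2-diol (racemic) | OCC(O)Cc1c(O[Si](C(C)C)(C(C)C)C(C)C)cc(OCc9ccccc9)cc1OCc9ccccc9 | intermediate (not isolated)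
13 | 2-[2,4-bis(benzyloxy)-6-(triisopropylsilyloxy)phenyl]acetaldehyde | O=CCc1c(O[Si](C(C)C)(C(C)C)C(C)C)cc(OCc9ccccc9)cc1OCc9ccccc9 | intermediate
14 | 3,4-bis(benzyloxy)phenylacetic acid | OC(=O)Cc1ccc(OCc9ccccc9)c(OCc9ccccc9)c1 | starting material
15 | (R)-4-benzyl-2-oxazolidinone | O=C1N[C@H](Cc2ccccc2)CO1 | starting material
16 | [3,4-bis(benzyloxy)phenyl]acetic pivalic anhydride | CC(C)(C)C(=O)OC(=O)Cc1ccc(OCc9ccccc9)c(OCc9ccccc9)c1 | intermediate (not isolated)
17 | (R)-4-benzyl-3-{[3,4-bis(benzyloxy)phenyl]acetyl}oxazolidin-2-one | O=C(Cc1ccc(OCc9ccccc9)c(OCc9ccccc9)c1)N1[C@H](Cc2ccccc2)COC1=O | intermediate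
18 | (Z)-dibutylboron enolate of 17 | CCCCB(CCCC)O/C(N1[C@H](Cc2ccccc2)COC1=O)=C\c1ccc(OCc9ccccc9)c(OCc9ccccc9)c1 | intermediate (not isolated)
19 | (R)-4-benzyl-3-[(2R,3S)-2-[3,4-bis(benzyloxy)phenyl]-4-[2,4-bis(benzyloxy)-6-(triisopropylsilyloxy)phenyl]-3-hydroxybutanoyl]oxazolidin-2-one | O=C(N1[C@H](Cc2ccccc2)COC1=O)[C@H](c1ccc(OCc9ccccc9)c(OCc9ccccc9)c1)[C@@H](O)Cc1c(O[Si](C(C)C)(C(C)C)C(C)C)cc(OCc9ccccc9)cc1OCc9ccccc9 | intermediate
20 | (2R,3S)-2-[3,4-bis(benzyloxy)phenyl]-4-[2,4-bis(benzyloxy)-6-(triisopropylsilyloxy)phenyl]-3-hydroxybutaneperoxoic acid | OOC(=O)[C@H](c1ccc(OCc9ccccc9)c(OCc9ccccc9)c1)[C@@H](O)Cc1c(O[Si](C(C)C)(C(C)C)C(C)C)cc(OCc9ccccc9)cc1OCc9ccccc9 | intermediate (not isolated)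
21 | (2R,3S)-2-[3,4-bis(benzyloxy)phenyl]-4-[2,4-bis(benzyloxy)-6-(triisopropylsilyloxy)phenyl]-3-hydroxybutanoic acid | OC(=O)[C@H](c1ccc(OCc9ccccc9)c(OCc9ccccc9)c1)[C@@H](O)Cc1c(O[Si](C(C)C)(C(C)C)C(C)C)cc(OCc9ccccc9)cc1OCc9ccccc9 | intermediate
22 | allyl ester of 21 (2R,3S) | C=CCOC(=O)[C@H](c1ccc(OCc9ccccc9)c(OCc9ccccc9)c1)[C@@H](O)Cc1c(O[Si](C(C)C)(C(C)C)C(C)C)cc(OCc9ccccc9)cc1OCc9ccccc9 | intermediate
23 | allyl (2R,3S)-2-[3,4-bis(benzyloxy)phenyl]-4-[2,4-bis(benzyloxy)-6-(triisopropylsilyloxy)phenyl]-3-(4-oxopentanoyloxy)butanoate | C=CCOC(=O)[C@H](c1ccc(OCc9ccccc9)c(OCc9ccccc9)c1)[C@@H](OC(=O)CCC(C)=O)Cc1c(O[Si](C(C)C)(C(C)C)C(C)C)cc(OCc9ccccc9)cc1OCc9ccccc9 | intermediate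
24 | allyl (2R,3S)-2-[3,4-bis(benzyloxy)phenyl]-4-[2,4-bis(benzyloxy)-6-hydroxyphenyl]-3-(4-oxopentanoyloxy)butanoate | C=CCOC(=O)[C@H](c1ccc(OCc9ccccc9)c(OCc9ccccc9)c1)[C@@H](OC(=O)CCC(C)=O)Cc1c(O)cc(OCc9ccccc9)cc1OCc9ccccc9 | intermediate
25 | octa-O-benzyl-EGCG 4β→C8' adduct; ring D = 2-hydroxy-4,6-bis(benzyloxy)phenyl with the C4a' chain CH2–CH(OLev)–CH(ArE)–CO2allyl (3'S, 2'R) | O=C(c6cc(OCc9ccccc9)c(OCc9ccccc9)c(OCc9ccccc9)c6)O[C@@H]1[C@@H](c2c(OCc9ccccc9)cc(OCc9ccccc9)c(C[C@H](OC(=O)CCC(C)=O)[C@@H](c4ccc(OCc9ccccc9)c(OCc9ccccc9)c4)C(=O)OCC=C)c2O)c7c(OCc9ccccc9)cc(OCc9ccccc9)cc7O[C@@H]1c5cc(OCc9ccccc9)c(OCc9ccccc9)c(OCc9ccccc9)c5 | intermediate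
26 | seco-acid (key-step precursor): as 25 with a free carboxylic acid at C2' (3'S, 2'R) and the free C8a' phenol | O=C(c6cc(OCc9ccccc9)c(OCc9ccccc9)c(OCc9ccccc9)c6)O[C@@H]1[C@@H](c2c(OCc9ccccc9)cc(OCc9ccccc9)c(C[C@H](OC(=O)CCC(C)=O)[C@@H](c4ccc(OCc9ccccc9)c(OCc9ccccc9)c4)C(=O)O)c2O)c7c(OCc9ccccc9)cc(OCc9ccccc9)cc7O[C@@H]1c5cc(OCc9ccccc9)c(OCc9ccccc9)c(OCc9ccccc9)c5 | intermediate
27 | C2' benzylic cation from 26 (3'R) | O=C(c6cc(OCc9ccccc9)c(OCc9ccccc9)c(OCc9ccccc9)c6)O[C@@H]1[C@@H](c2c(OCc9ccccc9)cc(OCc9ccccc9)c(C[C@H](OC(=O)CCC(C)=O)[CH+]c4ccc(OCc9ccccc9)c(OCc9ccccc9)c4)c2O)c7c(OCc9ccccc9)cc(OCc9ccccc9)cc7O[C@@H]1c5cc(OCc9ccccc9)c(OCc9ccccc9)c(OCc9ccccc9)c5 | intermediate (not isolated)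
28 | trans-4,5-disubstituted 2-(3-oxobutyl)-1,3-dioxolan-2-ylium ion bridging O3' and C2' | O=C(c6cc(OCc9ccccc9)c(OCc9ccccc9)c(OCc9ccccc9)c6)O[C@@H]1[C@@H](c2c(OCc9ccccc9)cc(OCc9ccccc9)c(C[C@@H]3O[C+](CCC(C)=O)O[C@H]3c4ccc(OCc9ccccc9)c(OCc9ccccc9)c4)c2O)c7c(OCc9ccccc9)cc(OCc9ccccc9)cc7O[C@@H]1c5cc(OCc9ccccc9)c(OCc9ccccc9)c(OCc9ccccc9)c5 | intermediate (not isolated)
29 | dodeca-O-benzyl-3'-O-levulinoyl-epigallocatechin-3-O-gallate-(4β→8)-catechin (key-step product; lower unit 2'R,3'S, 2',3'-trans) | O=C(c6cc(OCc9ccccc9)c(OCc9ccccc9)c(OCc9ccccc9)c6)O[C@@H]1[C@@H](c2c(OCc9ccccc9)cc(OCc9ccccc9)c3c2O[C@H](c4ccc(OCc9ccccc9)c(OCc9ccccc9)c4)[C@@H](OC(=O)CCC(C)=O)C3)c7c(OCc9ccccc9)cc(OCc9ccccc9)cc7O[C@@H]1c5cc(OCc9ccccc9)c(OCc9ccccc9)c(OCc9ccccc9)c5 | intermediate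
30 | dodeca-O-benzyl-epigallocatechin-3-O-gallate-(4β→8)-catechin (free 3'-OH) | O=C(c6cc(OCc9ccccc9)c(OCc9ccccc9)c(OCc9ccccc9)c6)O[C@@H]1[C@@H](c2c(OCc9ccccc9)cc(OCc9ccccc9)c3c2O[C@H](c4ccc(OCc9ccccc9)c(OCc9ccccc9)c4)[C@@H](O)C3)c7c(OCc9ccccc9)cc(OCc9ccccc9)cc7O[C@@H]1c5cc(OCc9ccccc9)c(OCc9ccccc9)c(OCc9ccccc9)c5 | intermediate
31 | epigallocatechin-3-O-gallate-(4β→8)-catechin (CNP0129434.1) | O=C(O[C@@H]1[C@@H](c2c(O)cc(O)c3c2O[C@H](c2ccc(O)c(O)c2)[C@@H](O)C3)c2c(O)cc(O)cc2O[C@@H]1c1cc(O)c(O)c(O)c1)c1cc(O)c(O)c(O)c1 | target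

Total steps: 18. Longest linear sequence: 14 steps (steps 4–7 and 9–18, from 7).

Steps most likely to fail

Step 16 (anodic decarboxylative ring closure). The likely failure processes are competing oxidation of the ring-D phenol or over-oxidation of the product at C2', and proton loss from the cation before ring closure. The fallback gives up the seco-acid and uses the known Lewis-acid coupling of flavan units. It sets out from 6, which would be condensed under Me3SiOTf in CH2Cl2 at −78 °C with an excess of 5,7,3',4'-tetra-O-benzyl-(+)-catechin F1, itself made from commercial (+)-catechin with BnBr and K2CO3. Benzylated catechins are known to react at C8, and the 4β face is the open one, so the product should be 30, where the route is rejoined.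

Step 14 (C4–C8' coupling). The likely failure processes are poor site selectivity between C8' and C6' of the open-chain ring D and self-condensation of the electrophile through its own ring A. The fallback reverses the order of ring closure and coupling. It sets out from 24, which would be deallylated with Pd(PPh3)4 and morpholine to the monomeric seco-acid F2. This would be cyclised under the conditions of step 16 to 3-O-levulinoyl-5,7,3',4'-tetra-O-benzyl-(+)-catechin F3. Coupling of F3 with 6 under Me3SiOTf, where the closed chroman directs attack to C8, would return to the route at 29.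

Step 13 (unmasking the ring-D phenol). The likely failure processes are fluoride-induced β-elimination of levulinic acid across C2'–C3', which passes through the acidic α-aryl ester position, and migration of the levulinoyl group to the liberated phenoxide. The fallback changes the order of unmasking and acylation so that fluoride never meets the β-acyloxy ester. It sets out from 22, whose silyl ether would be cleaved with Bu4NF/AcOH in THF to the phenol diol F4. Both hydroxyls would then be esterified with levulinic anhydride, pyridine and DMAP to the bis-levulinate F5. The aryl levulinate alone would finally be cleaved with NH4OAc in MeOH/THF at rt, conditions known to remove phenolic esters and spare alkyl esters, which would return to the route at 24.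

Further compounds

F1 | step 16 | 5,7,3',4'-tetra-O-benzyl-(+)-catechin (2R,3S) | O[C@H]1Cc2c(OCc9ccccc9)cc(OCc9ccccc9)cc2O[C@@H]1c1ccc(OCc9ccccc9)c(OCc9ccccc9)c1
F2 | step 14 | (2R,3S)-2-[3,4-bis(benzyloxy)phenyl]-4-[2,4-bis(benzyloxy)-6-hydroxyphenyl]-3-(4-oxopentanoyloxy)butanoic acid | OC(=O)[C@H](c1ccc(OCc9ccccc9)c(OCc9ccccc9)c1)[C@@H](OC(=O)CCC(C)=O)Cc1c(O)cc(OCc9ccccc9)cc1OCc9ccccc9
F3 | step 14 | 3-O-levulinoyl-5,7,3',4'-tetra-O-benzyl-(+)-catechin (2R,3S) | CC(=O)CCC(=O)O[C@H]1Cc2c(OCc9ccccc9)cc(OCc9ccccc9)cc2O[C@@H]1c1ccc(OCc9ccccc9)c(OCc9ccccc9)c1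
F4 | step 13 | allyl (2R,3S)-2-[3,4-bis(benzyloxy)phenyl]-4-[2,4-bis(benzyloxy)-6-hydroxyphenyl]-3-hydroxybutanoate | C=CCOC(=O)[C@H](c1ccc(OCc9ccccc9)c(OCc9ccccc9)c1)[C@@H](O)Cc1c(O)cc(OCc9ccccc9)cc1OCc9ccccc9
F5 | step 13 | allyl (2R,3S)-2-[3,4-bis(benzyloxy)phenyl]-4-[2,4-bis(benzyloxy)-6-(4-oxopentanoyloxy)phenyl]-3-(4-oxopentanoyloxy)butanoate | C=CCOC(=O)[C@H](c1ccc(OCc9ccccc9)c(OCc9ccccc9)c1)[C@@H](OC(=O)CCC(C)=O)Cc1c(OC(=O)CCC(C)=O)cc(OCc9ccccc9)cc1OCc9ccccc9
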